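**Retrosynthetic overview**
1. Target 23 ⇐ silylene and methyl-ester removal from 21; C1–C2 by Horner–Wadsworth–Emmons on methyl ketone 20; oxirane by OH-directed epoxidation of (Z)-allylic alcohol 18, whose C3 carbinol (from (R)-but-3-yn-2-ol) relays chirality to C4/C5 and is then oxidised away.
2. C11–C12 (key bond, sets C12): nickel-electrocatalytic doubly decarboxylative coupling of acid 11 with the malate-derived silylene acid 15.
3. C5–C6: nickel-electrocatalytic decarboxylative alkenylation of acid 4 with (Z)-vinyl iodide 8.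
4. Pieces: 4 from (R)-citronellic acid (C7) by cross-metathesis/hydrogenation; 8 from (R)-but-3-yn-2-ol; 15 from dimethyl (S)-malate (C13 by Fráter–Seebach hydroxymethylation).
5. Rings: no carbocycle; the temporary 1,3,2-dioxasilinane is closed first (step 6), the oxirane last (step 9).

Assumption: chain atoms are numbered C1 (enoic acid carbon) to C14 (carboxyl on the CH2OH-bearing carbon), and 1, 5 and 12 are bought as single enantiomers.

**Route**

Step 1
Reactants: 1 (R)-citronellic acid; 2 methyl acrylate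
Product: 4 (3R)-8-methoxy-3-methyl-8-oxooctanoic acid, via enoate acid 3 (not isolated)
Conditions: second-generation Grubbs catalyst RuCl2(=CHPh)(PCy3)(H2IMes) (3 mol %), 2 (4 equiv), CH2Cl2, 40 °C; then Pd/C (10 wt %), H2 (1 atm), MeOH, rt
Reagents that add atoms: none
Why: Olefin cross-metathesis of the prenyl-type alkene with the acrylate (isobutene lost) and hydrogenation add C11 plus the carboxyl carbon that is extruded in step 8, while the bought C7 stereocentre is untouched.

Step 2
Reactants: 5 (R)-but-3-yn-2-ol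
Product: 6 (R)-pent-3-yn-2-ol
Conditions: n-BuLi (2.1 equiv), THF, −78 °C; MeI (1.05 equiv), −78 °C → rt; H2O work-up
Reagents that add atoms: iodomethane, CI
Why: Acetylide alkylation of the dilithio species is C-selective, and the bought carbinol centre is not involved.

Step 3
Reactants: 6 (R)-pent-3-yn-2-ol
Product: 8 (2R,3Z)-4-iodopent-3-en-2-ol, via alkenylalanate 7 (not isolated)
Conditions: NaAlH2(OCH2CH2OCH3)2 (1.5 equiv), THF, 0 °C → rt; then I2 (1.5 equiv), −78 → 0 °C; aqueous work-up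
Reagents that add atoms: iodine, [I][I]
Why: Alkoxide-directed trans-hydroalumination of the propargylic alcohol puts aluminium on the distal carbon cis to the carbinol, and iodinolysis with retention gives the (Z)-iodide.

Step 4
Reactants: 4 (3R)-8-methoxy-3-methyl-8-oxooctanoic acid; 8 (2R,3Z)-4-iodopent-3-en-2-ol
Product: 10 methyl (6R,8Z,10R)-10-hydroxy-6,8-dimethylundec-8-enoate, via N-hydroxyphthalimide ester 9 (not isolated)
Conditions: N-hydroxyphthalimide, iPrN=C=NiPr (DIC), THF, rt; then 8 (1.5 equiv), NiCl2·6H2O (10 mol %), 2,2'-bipyridine (10 mol %), AgNO3 (0.3 equiv), DMF, Mg anode, RVC cathode, constant current, rt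
Reagents that add atoms: none
Why: Nickel-electrocatalytic decarboxylative alkenylation: cathodic reduction of the redox-active ester releases the primary C6 radical, which nickel joins to the alkenyl iodide with retention of the Z geometry, forming C5–C6 without touching a stereocentre.

Step 5
Reactants: 10 methyl (6R,8Z,10R)-10-hydroxy-6,8-dimethylundec-8-enoate
Product: 11 (6R,8Z,10R)-10-hydroxy-6,8-dimethylundec-8-enoic acid
Conditions: LiOH·H2O (3 equiv), THF/MeOH/H2O, rt; then 1 M HCl to pH 3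
Reagents that add atoms: lithium hydroxide, [Li+].[OH-]
Why: Saponification of the only ester frees the acid needed for the second decarboxylative coupling.

Step 6
Reactants: 12 dimethyl (S)-malate
Product: 14 dimethyl (4S,5R)-2,2-di-tert-butyl-1,3,2-dioxasilinane-4,5-dicarboxylate, via dilithium dialkoxide 13 (not isolated)
Conditions: LiN(iPr)2 (2.1 equiv), THF, −78 → −20 °C; CH2O (1.2 equiv, THF solution), −78 °C; then (tBu)2Si(OTf)2 (1.1 equiv), −78 → 0 °C
Reagents that add atoms: formaldehyde, C=O; di-tert-butylsilyl bis(trifluoromethanesulfonate), CC(C)(C)[Si](OS(=O)(=O)C(F)(F)F)(OS(=O)(=O)C(F)(F)F)C(C)(C)C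
Why: Fráter–Seebach reaction: the chelated dianion of the β-hydroxy ester adds to formaldehyde anti to the C2 oxygen, so the bought malate centre sets C13 (R), and the dialkoxide is trapped as the silylene before it can lactonise.

Step 7
Reactants: 14 dimethyl (4S,5R)-2,2-di-tert-butyl-1,3,2-dioxasilinane-4,5-dicarboxylate
Product: 15 (4S,5R)-2,2-di-tert-butyl-5-(methoxycarbonyl)-1,3,2-dioxasilinane-4-carboxylic acid
Conditions: LiOH·H2O (1.05 equiv), THF/H2O, 0 °C; then 1 M HCl to pH 3
Reagents that add atoms: lithium hydroxide, [Li+].[OH-]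
Why: Selective mono-saponification, because in the cis-diester chair the C4 ester is α-oxygenated and equatorial while the C5 ester is axial and slower to hydrolyse.

Step 8
Reactants: 11 (6R,8Z,10R)-10-hydroxy-6,8-dimethylundec-8-enoic acid; 15 (4S,5R)-2,2-di-tert-butyl-5-(methoxycarbonyl)-1,3,2-dioxasilinane-4-carboxylic acid
Product: 18 methyl (4S,5R)-2,2-di-tert-butyl-4-[(5R,7Z,9R)-9-hydroxy-5,7-dimethyldec-7-en-1-yl]-1,3,2-dioxasilinane-5-carboxylate, via N-hydroxyphthalimide ester 16 (not isolated), via N-hydroxyphthalimide ester 17 (not isolated)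
Conditions: 11 (1 equiv), 15 (3 equiv), N-hydroxyphthalimide, DIC, THF, rt; then NiCl2·6H2O (20 mol %), 2,2':6',2''-terpyridine (20 mol %), AgNO3 (0.3 equiv), NMP, Mg anode, RVC cathode, constant current, rt; dilute HCl work-up
Reagents that add atoms: none
Why: Proposed new method: a nickel-electrocatalytic doubly decarboxylative C(sp3)–C(sp3) coupling in which the secondary partner is a six-membered 1,3,2-dioxasilinan-4-yl (α-silyloxy) radical with an ester-bearing stereocentre next to the radical carbon, used to form C11–C12 and set C12; cathodic reduction of both redox-active esters gives the primary C11 radical, captured first by low-valent nickel, and the α-oxy C12 radical, which adds to the alkylnickel to give a dialkyl trivalent nickel species that reductively eliminates; the axial tert-butyl group on silicon shields the axial face of C12 and the C13 ester stays equatorial, so the new bond should form equatorially and trans to the ester, giving the (4S,5R) ring (12S) from the malate-derived C13; the closest known reaction type is the nickel-electrocatalytic doubly decarboxylative coupling of five-membered acetonide (tartrate-type) α-alkoxy redox-active esters, which couple trans to the neighbouring substituent.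

Step 9
Reactants: 18 methyl (4S,5R)-2,2-di-tert-butyl-4-[(5R,7Z,9R)-9-hydroxy-5,7-dimethyldec-7-en-1-yl]-1,3,2-dioxasilinane-5-carboxylate
Product: 19 methyl (4S,5R)-2,2-di-tert-butyl-4-[(5R)-6-{(2R,3S)-3-[(1R)-1-hydroxyethyl]-2-methyloxiran-2-yl}-5-methylhexyl]-1,3,2-dioxasilinane-5-carboxylate
Conditions: mCPBA (1.2 equiv), CH2Cl2, −10 °C
Reagents that add atoms: 3-chloroperoxybenzoic acid, OOC(=O)c1cccc(Cl)c1
Why: Hydroxyl-directed peracid epoxidation (Henbest type): in the Z-alkene, allylic 1,3-strain holds the carbinol C–H in the alkene plane and the hydrogen-bonded peracid delivers oxygen syn to OH, so the (R)-carbinol sets C4 (S) and C5 (R) of the only alkene present.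

Step 10
Reactants: 19 methyl (4S,5R)-2,2-di-tert-butyl-4-[(5R)-6-{(2R,3S)-3-[(1R)-1-hydroxyethyl]-2-methyloxiran-2-yl}-5-methylhexyl]-1,3,2-dioxasilinane-5-carboxylate
Product: 20 methyl (4S,5R)-4-[(5R)-6-{(2R,3R)-3-acetyl-2-methyloxiran-2-yl}-5-methylhexyl]-2,2-di-tert-butyl-1,3,2-dioxasilinane-5-carboxylate
Conditions: Dess–Martin periodinane (1.3 equiv), pyridine, CH2Cl2, 0 °C → rt
Reagents that add atoms: none
Why: Dess–Martin oxidation of the secondary epoxy alcohol gives the methyl ketone and erases the relay stereocentre without touching the epoxide (the descriptor at the oxirane CH changes only by priority).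

Step 11
Reactants: 20 methyl (4S,5R)-4-[(5R)-6-{(2R,3R)-3-acetyl-2-methyloxiran-2-yl}-5-methylhexyl]-2,2-di-tert-butyl-1,3,2-dioxasilinane-5-carboxylate
Product: 21 methyl (4S,5R)-2,2-di-tert-butyl-4-[(5R)-6-{(2R,3S)-3-[(2E)-4-methoxy-4-oxobut-2-en-2-yl]-2-methyloxiran-2-yl}-5-methylhexyl]-1,3,2-dioxasilinane-5-carboxylate
Conditions: (MeO)2P(O)CH2CO2Me (1.5 equiv), NaH (1.4 equiv), THF, 0 °C; then 20, 0 °C → rt
Reagents that add atoms: methyl 2-(dimethoxyphosphoryl)acetate, COC(=O)CP(=O)(OC)OC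
Why: Horner–Wadsworth–Emmons olefination of the methyl ketone places the bulky epoxide-bearing carbon trans to the ester (2E), and the weakly basic phosphonate anion leaves the epoxy ketone and C13 intact.

Step 12
Reactants: 21 methyl (4S,5R)-2,2-di-tert-butyl-4-[(5R)-6-{(2R,3S)-3-[(2E)-4-methoxy-4-oxobut-2-en-2-yl]-2-methyloxiran-2-yl}-5-methylhexyl]-1,3,2-dioxasilinane-5-carboxylate
Product: 23 (2E,4S,5R,7R,12S,13R)-4,5-epoxy-12-hydroxy-13-(hydroxymethyl)-3,5,7-trimethyltetradec-2-enedioic acid, via diol diester 22 (not isolated)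
Conditions: HF·pyridine, pyridine, THF, 0 °C; then aq. LiOH (6 equiv), MeOH, 0 °C → rt; then cold 0.5 M HCl to pH 4
Reagents that add atoms: lithium hydroxide, [Li+].[OH-]
Why: Buffered fluoride cleaves the silylene and hydroxide saponifies both methyl esters, conditions chosen so that the trisubstituted epoxide is never exposed to strong acid and no stereocentre is affected.

**Compound list**

1 | (R)-citronellic acid, (3R)-3,7-dimethyloct-6-enoic acid | OC(=O)C[C@H](C)CCC=C(C)C | starting material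
2 | methyl acrylate | C=CC(=O)OC | starting material
3 | (3R,6E)-8-methoxy-3-methyl-8-oxooct-6-enoic acid | OC(=O)C[C@H](C)CC/C=C/C(=O)OC | intermediate
4 | (3R)-8-methoxy-3-methyl-8-oxooctanoic acid | OC(=O)C[C@H](C)CCCCC(=O)OC | intermediate
5 | (R)-but-3-yn-2-ol | C[C@@H](O)C#C | starting material
6 | (R)-pent-3-yn-2-ol | C[C@@H](O)C#CC | intermediate
7 | sodium (5R)-2,2-bis(2-methoxyethoxy)-3,5-dimethyl-2,5-dihydro-1,2-oxaaluminol-2-uide (cyclic alkenylalanate) | [Na+].C[C@H]1O[Al-](OCCOC)(OCCOC)C(C)=C1 | intermediate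
8 | (2R,3Z)-4-iodopent-3-en-2-ol | C[C@@H](O)/C=C(/C)I | intermediate
9 | 1-(1,3-dioxoisoindolin-2-yl) 8-methyl (3R)-3-methyloctanedioate | COC(=O)CCCC[C@@H](C)CC(=O)ON1C(=O)c2ccccc2C1=O | intermediate
10 | methyl (6R,8Z,10R)-10-hydroxy-6,8-dimethylundec-8-enoate | C[C@@H](O)/C=C(/C)C[C@H](C)CCCCC(=O)OC | intermediate
11 | (6R,8Z,10R)-10-hydroxy-6,8-dimethylundec-8-enoic acid | C[C@@H](O)/C=C(/C)C[C@H](C)CCCCC(=O)O | intermediate
12 | dimethyl (S)-malate | COC(=O)C[C@H](O)C(=O)OC | starting material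
13 | dilithium dialkoxide of dimethyl (2S,3R)-2-hydroxy-3-(hydroxymethyl)butanedioate | [Li+].[Li+].COC(=O)[C@H](C[O-])[C@H]([O-])C(=O)OC | intermediate
14 | dimethyl (4S,5R)-2,2-di-tert-butyl-1,3,2-dioxasilinane-4,5-dicarboxylate | COC(=O)[C@H]1O[Si](C(C)(C)C)(C(C)(C)C)OC[C@H]1C(=O)OC | intermediate
15 | (4S,5R)-2,2-di-tert-butyl-5-(methoxycarbonyl)-1,3,2-dioxasilinane-4-carboxylic acid | OC(=O)[C@H]1O[Si](C(C)(C)C)(C(C)(C)C)OC[C@H]1C(=O)OC | intermediate
16 | 1,3-dioxoisoindolin-2-yl (6R,8Z,10R)-10-hydroxy-6,8-dimethylundec-8-enoate | C[C@@H](O)/C=C(/C)C[C@H](C)CCCCC(=O)ON1C(=O)c2ccccc2C1=O | intermediate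
17 | 4-(1,3-dioxoisoindolin-2-yl) 5-methyl (4S,5R)-2,2-di-tert-butyl-1,3,2-dioxasilinane-4,5-dicarboxylate | O=C(ON1C(=O)c2ccccc2C1=O)[C@H]1O[Si](C(C)(C)C)(C(C)(C)C)OC[C@H]1C(=O)OC | intermediate
18 | methyl (4S,5R)-2,2-di-tert-butyl-4-[(5R,7Z,9R)-9-hydroxy-5,7-dimethyldec-7-en-1-yl]-1,3,2-dioxasilinane-5-carboxylate | C[C@@H](O)/C=C(/C)C[C@H](C)CCCC[C@@H]1O[Si](C(C)(C)C)(C(C)(C)C)OC[C@H]1C(=O)OC | intermediate
19 | methyl (4S,5R)-2,2-di-tert-butyl-4-[(5R)-6-{(2R,3S)-3-[(1R)-1-hydroxyethyl]-2-methyloxiran-2-yl}-5-methylhexyl]-1,3,2-dioxasilinane-5-carboxylate | C[C@@H](O)[C@@H]1O[C@]1(C)C[C@H](C)CCCC[C@@H]1O[Si](C(C)(C)C)(C(C)(C)C)OC[C@H]1C(=O)OC | intermediate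
20 | methyl (4S,5R)-4-[(5R)-6-{(2R,3R)-3-acetyl-2-methyloxiran-2-yl}-5-methylhexyl]-2,2-di-tert-butyl-1,3,2-dioxasilinane-5-carboxylate | CC(=O)[C@@H]1O[C@]1(C)C[C@H](C)CCCC[C@@H]1O[Si](C(C)(C)C)(C(C)(C)C)OC[C@H]1C(=O)OC | intermediate
21 | methyl (4S,5R)-2,2-di-tert-butyl-4-[(5R)-6-{(2R,3S)-3-[(2E)-4-methoxy-4-oxobut-2-en-2-yl]-2-methyloxiran-2-yl}-5-methylhexyl]-1,3,2-dioxasilinane-5-carboxylate | C/C(=C\C(=O)OC)[C@@H]1O[C@]1(C)C[C@H](C)CCCC[C@@H]1O[Si](C(C)(C)C)(C(C)(C)C)OC[C@H]1C(=O)OC | intermediate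
22 | dimethyl (2E,4S,5R,7R,12S,13R)-4,5-epoxy-12-hydroxy-13-(hydroxymethyl)-3,5,7-trimethyltetradec-2-enedioate | C/C(=C\C(=O)OC)[C@@H]1O[C@]1(C)C[C@H](C)CCCC[C@H](O)[C@@H](CO)C(=O)OC | intermediate
23 | (2E,4S,5R,7R,12S,13R)-4,5-epoxy-12-hydroxy-13-(hydroxymethyl)-3,5,7-trimethyltetradec-2-enedioic acid | C/C(=C\C(=O)O)[C@@H]1O[C@]1(C)C[C@H](C)CCCC[C@H](O)[C@@H](CO)C(=O)O | target

**Step count and risks**

Total step count: 12. Longest linear sequence: 9 steps (from 5: steps 2, 3, 4, 5, 8, 9, 10, 11, 12).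

Step 8 (the proposed new step). The risks are poor cross-selectivity between the two radicals and an insufficient trans preference at C12, which the six-membered ring makes less certain than in five-membered cases. The fallback uses only known reactions, carries both East stereocentres in from the chiral pool, sets out from 1 (with 8) and comes back at 18. Ozonolysis of 1 (O3, CH2Cl2/MeOH, −78 °C) gives (3R)-3-methyl-6-oxohexanoic acid F1, reduced in the same flask with NaBH4 to (3R)-6-hydroxy-3-methylhexanoic acid F2. Its in situ ester 1,3-dioxoisoindolin-2-yl (3R)-6-hydroxy-3-methylhexanoate F3 is coupled with 8 under the conditions of step 4 to give (4R,6Z,8R)-4,6-dimethylnon-6-ene-1,8-diol F4. Separately, bought (R)-3-hydroxy-γ-butyrolactone (O=C1C[C@@H](O)CO1) is hydroxymethylated through its dianion (LiN(iPr)2, 2.1 equiv; CH2O). The ring forces the new group trans to the hydroxyl, which is the required 12S,13R pattern, giving (3R,4R)-4-hydroxy-3-(hydroxymethyl)oxolan-2-one F5. HBr in AcOH followed by MeOH opens the lactone to methyl (2R,3R)-4-bromo-3-hydroxy-2-(hydroxymethyl)butanoate F6, and (tBu)2Si(OTf)2 with 2,6-lutidine gives methyl (4R,5R)-4-(bromomethyl)-2,2-di-tert-butyl-1,3,2-dioxasilinane-5-carboxylate F7. The primary hydroxyl of F4 is condensed with 5,7-di-tert-butyl-3-phenylbenzoxazolium tetrafluoroborate (pyridine) to 2-{[(4R,6Z,8R)-8-hydroxy-4,6-dimethylnon-6-en-1-yl]oxy}-5,7-di-tert-butyl-3-phenyl-2,3-dihydro-1,3-benzoxazole F8. The known nickel/photoredox deoxygenative alkyl–alkyl coupling of F8 with F7 ([Ir(ppy)2(dtbbpy)]PF6, NiBr2 with 4,4'-di-tert-butyl-2,2'-bipyridine, quinuclidine, blue LEDs) forms C10–C11 and gives 18.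

Step 6. The risks are oligomeric hemiacetal alkoxides from formaldehyde and lactonisation of the aldolate onto the neighbouring ester before the silylene closes. The fallback sets out from 12 and comes back at 14. The same dianion is alkylated with benzyl chloromethyl ether (standard Fráter–Seebach alkylation, same anti sense) to give dimethyl (2S,3R)-3-[(benzyloxy)methyl]-2-hydroxybutanedioate F9. Hydrogenolysis (H2, Pd/C, EtOAc) gives dimethyl (2S,3R)-2-hydroxy-3-(hydroxymethyl)butanedioate F10, which is silylated at once with (tBu)2Si(OTf)2 and 2,6-lutidine (CH2Cl2, 0 °C) to give 14.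

Step 4. The risks are protodeiodination of the unprotected hydroxy iodide, homocoupling, and slow capture of the β-branched primary radical. The fallback replaces the radical coupling by a two-electron cross-coupling, sets out from 4 (with 8) and comes back at 10. Photochemical iododecarboxylation of 4 (PhI(OAc)2, I2, hν, cyclohexane) gives methyl (6R)-7-iodo-6-methylheptanoate F11. Zinc insertion (Zn dust, LiCl, THF, 40 °C) gives iodo[(2R)-7-methoxy-2-methyl-7-oxoheptyl]zinc F12. Negishi coupling with 8 (Pd(OAc)2, SPhos, THF, rt; an extra equivalent of F12 covers the free hydroxyl) proceeds with retention of the Z geometry and gives 10.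

**Further compounds**

F1 | step 8 | (3R)-3-methyl-6-oxohexanoic acid | OC(=O)C[C@H](C)CCC=O
F2 | step 8 | (3R)-6-hydroxy-3-methylhexanoic acid | OC(=O)C[C@H](C)CCCO
F3 | step 8 | 1,3-dioxoisoindolin-2-yl (3R)-6-hydroxy-3-methylhexanoate | OCCC[C@@H](C)CC(=O)ON1C(=O)c2ccccc2C1=O
F4 | step 8 | (4R,6Z,8R)-4,6-dimethylnon-6-ene-1,8-diol | C[C@@H](O)/C=C(/C)C[C@H](C)CCCO
F5 | step 8 | (3R,4R)-4-hydroxy-3-(hydroxymethyl)oxolan-2-one | O=C1[C@H](CO)[C@@H](O)CO1
F6 | step 8 | methyl (2R,3R)-4-bromo-3-hydroxy-2-(hydroxymethyl)butanoate | COC(=O)[C@H](CO)[C@@H](O)CBr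
F7 | step 8 | methyl (4R,5R)-4-(bromomethyl)-2,2-di-tert-butyl-1,3,2-dioxasilinane-5-carboxylate | BrC[C@@H]1O[Si](C(C)(C)C)(C(C)(C)C)OC[C@H]1C(=O)OC
F8 | step 8 | 2-{[(4R,6Z,8R)-8-hydroxy-4,6-dimethylnon-6-en-1-yl]oxy}-5,7-di-tert-butyl-3-phenyl-2,3-dihydro-1,3-benzoxazole | C[C@@H](O)/C=C(/C)C[C@H](C)CCCOC1Oc2c(C(C)(C)C)cc(C(C)(C)C)cc2N1c1ccccc1
F9 | step 6 | dimethyl (2S,3R)-3-[(benzyloxy)methyl]-2-hydroxybutanedioate | COC(=O)[C@H](COCc1ccccc1)[C@H](O)C(=O)OC
F10 | step 6 | dimethyl (2S,3R)-2-hydroxy-3-(hydroxymethyl)butanedioate | COC(=O)[C@H](CO)[C@H](O)C(=O)OC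
F11 | step 4 | methyl (6R)-7-iodo-6-methylheptanoate | IC[C@H](C)CCCCC(=O)OC
F12 | step 4 | iodo[(2R)-7-methoxy-2-methyl-7-oxoheptyl]zinc | I[Zn]C[C@H](C)CCCCC(=O)OC
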